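**Retrosynthetic overview**
1. Target 14 ⇐ potassium 5,7-di-O-benzyl sulfate 12, by hydrogenolysis of the two benzyl ethers and protonation.
2. 12 ⇐ C2–C1′ bond: chromone 7 is used as a C2 carbanion (2-zincated chromone, a β-acylvinyl, homoenolate-type d3 donor at the carbon that is normally the electrophilic β-position) and joined to the electrophilic ipso carbon of aryl iodide 10, which already carries the sulfate.
3. 7 ⇐ o-hydroxyacetophenone 5 plus one carbon (DMF-DMA), closing the pyranone (C) ring.
4. 5 ⇐ phloroacetophenone 1 (4,6-di-O-benzylation, para-hydroxylation, O-methylation); 10 ⇐ 4-iodophenol 8 + SO3.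
5. Ring order: A ring bought (1), C ring built in step 4, B ring bought (8) and attached in step 6.

Assumption: the target has no stereocentre or stereogenic double bond, so there is nothing to control stereochemically; it is drawn as the free hydrogen sulfate and is carried as its potassium salt until the last work-up.

**Route**

Step 1
Reactants: 1 2,4,6-trihydroxyacetophenone
Product: 2 1-[2,4-bis(benzyloxy)-6-hydroxyphenyl]ethan-1-one
Conditions: BnBr (2.1 equiv), K2CO3 (2.2 equiv), DMF, 0 °C to rt, N2
Reagents that add atoms: benzyl bromide, BrCc1ccccc1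
Why: Williamson etherification; the 4-OH and one ortho-OH are benzylated, while the remaining ortho-OH is hydrogen-bonded to the acetyl group and stays free.

Step 2
Reactants: 2 1-[2,4-bis(benzyloxy)-6-hydroxyphenyl]ethan-1-one
Product: 4 1-[2,4-bis(benzyloxy)-3,6-dihydroxyphenyl]ethan-1-one, via potassium aryl sulfate 3 (not isolated)
Conditions: K2S2O8 (1.2 equiv), 10% aq. KOH/pyridine, 0 °C to rt, 36 h; acidify to pH 4 and extract unreacted 2; then 2 M HCl (cat.), Na2SO3, toluene, 85 °C
Reagents that add atoms: potassium persulfate, [K+].[K+].[O-]S(=O)(=O)OOS(=O)(=O)[O-]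
Why: Elbs persulfate oxidation; the phenolate attacks peroxydisulfate through its only para carbon (C3), and the resulting aryl sulfate is hydrolysed by acid to the hydroquinone.

Step 3
Reactants: 4 1-[2,4-bis(benzyloxy)-3,6-dihydroxyphenyl]ethan-1-one
Product: 5 1-[2,4-bis(benzyloxy)-6-hydroxy-3-methoxyphenyl]ethan-1-one
Conditions: MeI (1.1 equiv), K2CO3 (1.2 equiv), acetone, 45 °C, N2
Reagents that add atoms: iodomethane, CI
Why: Williamson methylation; with one equivalent only the non-chelated 3-OH reacts, because the 6-OH is locked in the hydrogen bond to the ketone.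

Step 4
Reactants: 5 1-[2,4-bis(benzyloxy)-6-hydroxy-3-methoxyphenyl]ethan-1-one
Product: 7 5,7-bis(benzyloxy)-6-methoxy-4H-chromen-4-one, via enaminone 6 (not isolated)
Conditions: DMF-DMA (3 equiv), toluene, 100 °C; evaporate; AcOH, 90 °C
Reagents that add atoms: N,N-dimethylformamide dimethyl acetal, COC(OC)N(C)C
Why: Enaminone chromone synthesis; condensation of the methyl ketone with the amide acetal, then acid-promoted addition of the phenol to the enaminone β-carbon with loss of dimethylamine, closes the C ring and leaves C2–H free.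

Step 5
Reactants: 8 4-iodophenol
Product: 10 potassium 4-iodophenyl sulfate, via pyridinium 4-iodophenyl sulfate 9 (not isolated)
Conditions: SO3·pyridine (2 equiv), pyridine, 50 °C; then aq. KOH to pH 9; recrystallise (H2O/EtOH), dry over P2O5 in vacuo
Reagents that add atoms: sulfur trioxide pyridine complex, [O-]S(=O)(=O)[n+]1ccccc1; potassium hydroxide, [K+].[OH-]
Why: O-sulfonation of a phenol with SO3·pyridine; exchange to the potassium salt removes the acidic N–H that would quench the organozinc in step 6.

Step 6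
Reactants: 7 5,7-bis(benzyloxy)-6-methoxy-4H-chromen-4-one; 10 potassium 4-iodophenyl sulfate
Product: 12 potassium 4-[5,7-bis(benzyloxy)-6-methoxy-4-oxo-4H-chromen-2-yl]phenyl sulfate, via bis(chromon-2-yl)zinc 11 (not isolated)
Conditions: 7 (1.2 equiv), TMP2Zn·2MgCl2·2LiCl (0.65 equiv), THF, −30 °C, 1 h; then 10 (1.0 equiv), Pd(dba)2 (3 mol %), P(2-furyl)3 (6 mol %), THF/NMP 1:1, 50 °C
Reagents that add atoms: none
Why: Deprotonative zincation followed by Negishi cross-coupling; with MgCl2 bound to C4=O/5-OBn the C2–H is the most acidic site, so the normally electrophilic C2 becomes a β-acylvinyl (homoenolate-type) zinc nucleophile that couples with the electrophilic aryl iodide, and the sulfate monoanion is inert to both organozinc and Pd(0).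

Step 7
Reactants: 12 potassium 4-[5,7-bis(benzyloxy)-6-methoxy-4-oxo-4H-chromen-2-yl]phenyl sulfate
Product: 14 hispidulin 4'-sulfate (4-(5,7-dihydroxy-6-methoxy-4-oxo-4H-chromen-2-yl)phenyl hydrogen sulfate), via potassium hispidulin 4'-sulfate 13 (not isolated)
Conditions: H2 (1 atm), 10% Pd/C, MeOH/THF/H2O, rt; filter; then 1 M HCl (1.0 equiv), 0 °C; C18 desalting, lyophilise
Reagents that add atoms: none
Why: Catalytic hydrogenolysis of the two aryl benzyl ethers; the aryl sulfate and the conjugated C2=C3 bond survive at 1 atm and rt, and cold stoichiometric acid gives the hydrogen sulfate without hydrolysis.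

**Compound list**
1 | 2,4,6-trihydroxyacetophenone | CC(=O)c1c(O)cc(O)cc1O | starting material
2 | 1-[2,4-bis(benzyloxy)-6-hydroxyphenyl]ethan-1-one | CC(=O)c1c(O)cc(OCc2ccccc2)cc1OCc1ccccc1 | intermediate
3 | potassium 3-acetyl-2,6-bis(benzyloxy)-4-hydroxyphenyl sulfate | CC(=O)c1c(O)cc(OCc2ccccc2)c(OS(=O)(=O)[O-])c1OCc1ccccc1.[K+] | intermediate
4 | 1-[2,4-bis(benzyloxy)-3,6-dihydroxyphenyl]ethan-1-one | CC(=O)c1c(O)cc(OCc2ccccc2)c(O)c1OCc1ccccc1 | intermediate
5 | 1-[2,4-bis(benzyloxy)-6-hydroxy-3-methoxyphenyl]ethan-1-one | CC(=O)c1c(O)cc(OCc2ccccc2)c(OC)c1OCc1ccccc1 | intermediate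
6 | (E)-1-[2,4-bis(benzyloxy)-6-hydroxy-3-methoxyphenyl]-3-(dimethylamino)prop-2-en-1-one | CN(C)/C=C/C(=O)c1c(O)cc(OCc2ccccc2)c(OC)c1OCc1ccccc1 | intermediate
7 | 5,7-bis(benzyloxy)-6-methoxy-4H-chromen-4-one | COc1c(OCc2ccccc2)cc2occc(=O)c2c1OCc1ccccc1 | intermediate
8 | 4-iodophenol | Oc1ccc(I)cc1 | starting material
9 | pyridinium 4-iodophenyl sulfate | [O-]S(=O)(=O)Oc1ccc(I)cc1.c1cc[nH+]cc1 | intermediate
10 | potassium 4-iodophenyl sulfate | [K+].[O-]S(=O)(=O)Oc1ccc(I)cc1 | intermediate
11 | bis[5,7-bis(benzyloxy)-6-methoxy-4-oxo-4H-chromen-2-yl]zinc (as its MgCl2/LiCl complex) | COc1c(OCc2ccccc2)cc2oc([Zn]c3cc(=O)c4c(OCc5ccccc5)c(OC)c(OCc5ccccc5)cc4o3)cc(=O)c2c1OCc1ccccc1 | intermediate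
12 | potassium 4-[5,7-bis(benzyloxy)-6-methoxy-4-oxo-4H-chromen-2-yl]phenyl sulfate | COc1c(OCc2ccccc2)cc2oc(-c3ccc(OS(=O)(=O)[O-])cc3)cc(=O)c2c1OCc1ccccc1.[K+] | intermediate
13 | potassium 4-(5,7-dihydroxy-6-methoxy-4-oxo-4H-chromen-2-yl)phenyl sulfate | COc1c(O)cc2oc(-c3ccc(OS(=O)(=O)[O-])cc3)cc(=O)c2c1O.[K+] | intermediate
14 | hispidulin 4'-sulfate | COc1c(O)cc2oc(-c3ccc(OS(=O)(=O)O)cc3)cc(=O)c2c1O | target

**Count and risks**
Total steps: 7. Longest linear sequence: 6 (steps 1, 2, 3, 4, 6, 7); step 5 is a one-step side branch.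

Step 6 is the most likely to fail, because the coupling partner is an ionic, hygroscopic salt that may be poorly soluble or may carry water into the organozinc. The fallback sets out from 7 and comes back at 12. Compound 7 is zincated as in step 6 but coupled with neutral, THF-soluble 4-iodophenyl acetate (commercial) to give 4-[5,7-bis(benzyloxy)-6-methoxy-4-oxo-4H-chromen-2-yl]phenyl acetate F1. Methanolysis (K2CO3, MeOH/THF, rt) gives 5,7-bis(benzyloxy)-2-(4-hydroxyphenyl)-6-methoxy-4H-chromen-4-one F2. Its only free phenol is then sulfated (SO3·pyridine, pyridine, then aq. KOH) to give 12, so the sulfate is introduced after the C–C bond instead of before it.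

Step 2 is the second risk, because Elbs oxidations give modest conversions and the para position here is flanked by two benzyloxy groups. The fallback sets out from 2 and comes back at 4. Teuber oxidation of 2 with Fremy's salt (K2[ON(SO3)2], KH2PO4 buffer, acetone/H2O) gives 2-acetyl-3,5-bis(benzyloxy)cyclohexa-2,5-diene-1,4-dione F3. Reduction with Na2S2O4 (EtOAc/H2O) then gives hydroquinone 4, replacing the two-electron persulfate substitution by a radical quinone-forming oxidation and reduction.

Step 7 is the third risk, through partial reduction of the C2=C3 bond or catalyst-related loss of material. The fallback sets out from 12 and comes back at 13. The benzyl ethers are cleaved without hydrogen by SN2 attack of thiophenolate at the benzylic carbons (PhSH, K2CO3, NMP, 80 °C). The 5- and 7-phenoxides are good leaving groups because they are conjugated with C4=O, and the sulfate monoanion is not electrophilic. This gives 13 directly, which is protonated as in step 7; the fallback makes no new compound (F0).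

**Further compounds**
F1 | step 6 | 4-[5,7-bis(benzyloxy)-6-methoxy-4-oxo-4H-chromen-2-yl]phenyl acetate | COc1c(OCc2ccccc2)cc2oc(-c3ccc(OC(C)=O)cc3)cc(=O)c2c1OCc1ccccc1
F2 | step 6 | 5,7-bis(benzyloxy)-2-(4-hydroxyphenyl)-6-methoxy-4H-chromen-4-one | COc1c(OCc2ccccc2)cc2oc(-c3ccc(O)cc3)cc(=O)c2c1OCc1ccccc1
F3 | step 2 | 2-acetyl-3,5-bis(benzyloxy)cyclohexa-2,5-diene-1,4-dione | CC(=O)C1=C(OCc2ccccc2)C(=O)C(OCc2ccccc2)=CC1=O
F0 | step 7 | none | none
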